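**Remark.** The target is read as the 3α-angelate, a (Z)-2-methylbut-2-enoate, of 3α,4α,11-trihydroxyeudesm-6-en-8-one, (3R,4S,5R,10R). Eudesmane atom numbers are used throughout, also for the acyclic intermediates: ring A = C1–C5 and C10, ring B = C5–C10, C11 = the carbinol carbon on C7.

## Retrosynthetic overview

1. The angelate goes on last, at the only secondary hydroxyl of a 3α,4α,11-triol; the cis-diol comes from α-face dihydroxylation of a C3=C4 alkene in a trans-fused bicyclic dienone.
2. That dienone comes from one intramolecular Diels–Alder reaction of an acyclic, achiral trienone: diene C2=C3–C4(CH3)=C5, dienophile C1H2=C10(CH3), tether C6=C7(C11)–C8(=O)–C9. Bonds C1–C2 and C5–C10 form together, so ring A (cycloadduct ring) and ring B (tether ring) close in the same step and C5 and C10 are set.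
3. Enabling feature: in ring B the C8 ketone is joined through C6=C7 to C5, so the ring A diene is the electron-poor end of a trienone. The C11 hydroxyl on C7 lies 1,3 to the C8 oxygen, a chelation site for a chiral Lewis acid right beside the C9–C10 arm. C10 with its methyl and C1 maps onto a plain 2-methylallyl group.
4. The trienone comes from oxidation of a 2-methylallyl carbinol, made from a (Z)-configured C8 aldehyde, made from a vinyl bromide carrying the C11 carbinol, made by Z-selective bromo-Wittig olefination of (E)-3-methylpenta-2,4-dienal.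
5. Ring order: no ring before the key step; rings A and B together in it.

Key step: step 8

## Route

Step 1
Reactants: 1 (2E)-3-methylpent-2-en-4-yn-1-ol
Product: 2 (2E)-3-methylpenta-2,4-dien-1-ol
Conditions: H2 (1 atm), 5% Pd/CaCO3 poisoned with Pb(OAc)2, quinoline, EtOAc, 0 °C to rt, stopped after 1 equiv H2
Reagents that add atoms: none
Why: Semi-hydrogenation over lead-poisoned palladium should stop at the vinyl group and leave the (E)-trisubstituted alkene untouched; no stereocentre is formed.

Step 2
Reactants: 2 (2E)-3-methylpenta-2,4-dien-1-ol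
Product: 3 (2E)-3-methylpenta-2,4-dienal
Conditions: MnO2 (activated, 15 equiv), CH2Cl2, rt; filtered and used as a solution
Reagents that add atoms: none
Why: MnO2 oxidises the primary allylic alcohol to the enal without E/Z isomerisation (allylic alcohol oxidation).

Step 3
Reactants: 3 (2E)-3-methylpenta-2,4-dienal; 4 methyl (triphenylphosphoranylidene)acetate
Product: 6 methyl (2Z,4E)-2-bromo-5-methylhepta-2,4,6-trienoate, via bromo ylide 5 (not isolated)
Conditions: 4, NBS, CH2Cl2, −20 °C; then 3, −20 °C to rt
Reagents that add atoms: N-bromosuccinimide, O=C1CCC(=O)N1Br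
Why: Bromination of the stabilised ylide followed by Wittig reaction should place the ester trans to the dienyl chain (stabilised-ylide selectivity), hence bromine cis to C5, which fixes the later cis relation of C5 and C8.

Step 4
Reactants: 6 methyl (2Z,4E)-2-bromo-5-methylhepta-2,4,6-trienoate
Product: 8 (3Z,5E)-3-bromo-2,6-dimethylocta-3,5,7-trien-2-ol, via methyl ketone 7 (not isolated)
Conditions: MeMgBr (2.5 equiv), THF, −40 to 0 °C; aq NH4Cl
Reagents that add atoms: methylmagnesium bromide, C[Mg]Br
Why: Double Grignard addition to the ester gives the C11 tertiary carbinol; the vinyl bromide is inert to MeMgBr and the alkene geometry is untouched.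

Step 5
Reactants: 8 (3Z,5E)-3-bromo-2,6-dimethylocta-3,5,7-trien-2-ol
Product: 10 (2Z,4E)-2-(2-hydroxypropan-2-yl)-5-methylhepta-2,4,6-trienal, via dilithio species 9 (not isolated)
Conditions: t-BuLi (3.1 equiv), Et2O, −78 °C; DMF, −78 to 0 °C; aq NH4Cl
Reagents that add atoms: N,N-dimethylformamide, CN(C)C=O
Why: Deprotonation and bromine–lithium exchange give a configurationally stable alkoxide-bearing vinyllithium that is formylated with retention (Bouveault formylation), so the formyl carbon C8 ends cis to the dienyl chain.

Step 6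
Reactants: 10 (2Z,4E)-2-(2-hydroxypropan-2-yl)-5-methylhepta-2,4,6-trienal; 11 2-methylallylmagnesium chloride
Product: 12 (5E,7E)-5-(2-hydroxypropan-2-yl)-2,8-dimethyldeca-1,5,7,9-tetraen-4-ol (racemic at the new carbinol carbon)
Conditions: 11 (2.2 equiv), THF, −78 to 0 °C; aq NH4Cl
Reagents that add atoms: none
Why: 1,2-Grignard addition of the allylic reagent to the enal installs the C9–C10(=C1) dienophile arm; the new carbinol centre is formed as the racemate and is erased in step 7.

Step 7
Reactants: 12 (5E,7E)-5-(2-hydroxypropan-2-yl)-2,8-dimethyldeca-1,5,7,9-tetraen-4-ol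
Product: 13 (5Z,7E)-5-(2-hydroxypropan-2-yl)-2,8-dimethyldeca-1,5,7,9-tetraen-4-one
Conditions: Dess–Martin periodinane (1.2 equiv), pyridine, CH2Cl2, 0 °C; short silica plug, used at once
Reagents that add atoms: none
Why: Dess–Martin oxidation converts the secondary allylic alcohol to the ketone under buffered, non-basic conditions that should leave the tertiary alcohol and the β,γ-alkene in place.

Step 8
Reactants: 13 (5Z,7E)-5-(2-hydroxypropan-2-yl)-2,8-dimethyldeca-1,5,7,9-tetraen-4-one
Product: 14 (4aR,8aR)-3-(2-hydroxypropan-2-yl)-5,8a-dimethyl-4a,7,8,8a-tetrahydronaphthalen-2(1H)-one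
Conditions: 3,3'-bis(triphenylsilyl)-1,1'-bi-2-naphthol (20 mol%, the enantiomer that gives 14) + AlMe3 (20 mol%), CH2Cl2, rt, 1 h; then 13, −20 °C to rt; aq potassium sodium tartrate
Reagents that add atoms: none
Why: Proposed new method: the C11 hydroxyl protonolyses the Al–CH3 bond of the catalyst and the C8 carbonyl closes a six-membered O–Al–O chelate, which lowers the LUMO of the C2=C3–C4=C5 diene through C6=C7–C8=O so that the unactivated 1,1-disubstituted alkene C1=C10 adds in an asynchronous, concerted inverse-electron-demand intramolecular Diels–Alder reaction (C1–C2 and C5–C10 formed together), after which the product alkoxide is exchanged for the hydroxyl of the next substrate molecule. The closest known reaction types are Lewis acid-promoted type 1 intramolecular Diels–Alder reactions of deca-1,3,9-trienes, chiral binaphtholate-boron chelates of peri-hydroxy quinones in asymmetric Diels–Alder reactions, and chiral Lewis acid-catalysed inverse-demand cycloadditions of chelating electron-poor dienes such as 3-alkoxycarbonyl-2-pyrones. Ring A is closed as the [4+2] cyclohexene (C1, C2, C3, C4, C5, C10) and ring B as the six-membered tether ring through C5–C10 (fused mode), its cis-configured enone, planar in the chelate, holding C9 on the same side as C5. C5 and C10 are set relative to each other by the (E) geometry at C4=C5 and the anti (trans-fused) transition state, which keeps the C4=C5–C6=C7 torsion near s-trans and so retains the activating conjugation that the syn (cis-fused) array loses; their absolute sense is set by the binaphtholate, whose 3-triphenylsilyl group shields one face of the chelate plane next to C9 so that C10 swings to the open face; the ligand enantiomer that delivers the (4aR,8aR) product is chosen by trial. The step needs regiocontrol (fixed by the four-atom tether), trans ring fusion and one enantioface (secured in the substrate by the 1,3-hydroxy ketone chelation site beside C9, the E diene and the rigid cis-enone tether), and chemoselectivity over the enolisable C9 methylene (secured by the mild, covalently bound Lewis acid at low temperature).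

Step 9
Reactants: 14 (4aR,8aR)-3-(2-hydroxypropan-2-yl)-5,8a-dimethyl-4a,7,8,8a-tetrahydronaphthalen-2(1H)-one
Product: 16 (4aR,5S,6R,8aR)-5,6-dihydroxy-3-(2-hydroxypropan-2-yl)-5,8a-dimethyl-4a,5,6,7,8,8a-hexahydronaphthalen-2(1H)-one, via osmate ester 15 (not isolated)
Conditions: K2OsO4·2H2O (2 mol%), NMO (1.5 equiv), acetone/H2O 4:1, 0 °C to rt; aq Na2SO3
Reagents that add atoms: osmium tetroxide (formed in the flask from K2OsO4·2H2O and NMO), O=[Os](=O)(=O)=O; N-methylmorpholine N-oxide, C[N+]1([O-])CCOCC1; water, O
Why: Catalytic OsO4/NMO syn-dihydroxylation should attack the electron-rich trisubstituted C3=C4 alkene in preference to the enone, from the α face opposite the axial C10 methyl, setting C3 (R) and C4 (S) as the 3α,4α-cis-diol.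

Step 10
Reactants: 16 (4aR,5S,6R,8aR)-5,6-dihydroxy-3-(2-hydroxypropan-2-yl)-5,8a-dimethyl-4a,5,6,7,8,8a-hexahydronaphthalen-2(1H)-one; 17 angelic acid, (2Z)-2-methylbut-2-enoic acid
Product: 19 (1S,2R,4aR,8aR)-1-hydroxy-7-(2-hydroxypropan-2-yl)-1,4a-dimethyl-6-oxo-1,2,3,4,4a,5,6,8a-octahydronaphthalen-2-yl (2Z)-2-methylbut-2-enoate, via mixed anhydride 18 (not isolated)
Conditions: 17, 2,4,6-trichlorobenzoyl chloride, Et3N, toluene, rt; then 16, 75 °C
Reagents that add atoms: none
Why: Yamaguchi esterification through the mixed anhydride acylates only the secondary 3α-hydroxyl (the other two are tertiary) and, run without DMAP, is known to keep the (Z) geometry of angelates.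

## Compound list

1 | (2E)-3-methylpent-2-en-4-yn-1-ol | OC/C=C(C)/C#C | starting material
2 | (2E)-3-methylpenta-2,4-dien-1-ol | OC/C=C(C)/C=C | intermediate
3 | (2E)-3-methylpenta-2,4-dienal | O=C/C=C(C)/C=C | intermediate
4 | methyl (triphenylphosphoranylidene)acetate | COC(=O)C=P(c1ccccc1)(c1ccccc1)c1ccccc1 | starting material
5 | methyl bromo(triphenylphosphoranylidene)acetate (bromo ylide) | COC(=O)C(Br)=P(c1ccccc1)(c1ccccc1)c1ccccc1 | intermediate (not isolated)
6 | methyl (2Z,4E)-2-bromo-5-methylhepta-2,4,6-trienoate | COC(=O)/C(Br)=C/C=C(C)/C=C | intermediate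
7 | (3Z,5E)-3-bromo-6-methylocta-3,5,7-trien-2-one (methyl ketone) | CC(=O)/C(Br)=C/C=C(C)/C=C | intermediate (not isolated)
8 | (3Z,5E)-3-bromo-2,6-dimethylocta-3,5,7-trien-2-ol | CC(C)(O)/C(Br)=C/C=C(C)/C=C | intermediate
9 | lithium alkoxide/vinyllithium of 8 (lithium in place of bromine, geometry retained) | CC(C)(O[Li])/C([Li])=C/C=C(C)/C=C | intermediate (not isolated)
10 | (2Z,4E)-2-(2-hydroxypropan-2-yl)-5-methylhepta-2,4,6-trienal | CC(C)(O)/C(C=O)=C/C=C(C)/C=C | intermediate
11 | 2-methylallylmagnesium chloride | C=C(C)C[Mg]Cl | starting material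
12 | (5E,7E)-5-(2-hydroxypropan-2-yl)-2,8-dimethyldeca-1,5,7,9-tetraen-4-ol, racemic (same alkene geometry as 13; the descriptor differs only by CIP priority) | CC(C)(O)/C(C(O)CC(C)=C)=C/C=C(C)/C=C | intermediate
13 | (5Z,7E)-5-(2-hydroxypropan-2-yl)-2,8-dimethyldeca-1,5,7,9-tetraen-4-one | CC(C)(O)/C(C(=O)CC(C)=C)=C/C=C(C)/C=C | intermediate
14 | (4aR,8aR)-3-(2-hydroxypropan-2-yl)-5,8a-dimethyl-4a,7,8,8a-tetrahydronaphthalen-2(1H)-one | CC1=CCC[C@]2(C)CC(=O)C(C(C)(C)O)=C[C@@H]12 | intermediate
15 | cyclic osmate ester of 16 across the 3α,4α-oxygens | O=[Os]1(=O)O[C@@H]2CC[C@]3(C)CC(=O)C(C(C)(C)O)=C[C@H]3[C@]2(C)O1 | intermediate (not isolated)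
16 | (4aR,5S,6R,8aR)-5,6-dihydroxy-3-(2-hydroxypropan-2-yl)-5,8a-dimethyl-4a,5,6,7,8,8a-hexahydronaphthalen-2(1H)-one | O[C@@H]1CC[C@]2(C)CC(=O)C(C(C)(C)O)=C[C@H]2[C@]1(C)O | intermediate
17 | angelic acid, (2Z)-2-methylbut-2-enoic acid | C/C=C(/C)C(=O)O | starting material
18 | (2Z)-2-methylbut-2-enoic 2,4,6-trichlorobenzoic anhydride | C/C=C(/C)C(=O)OC(=O)c1c(Cl)cc(Cl)cc1Cl | intermediate (not isolated)
19 | (1S,2R,4aR,8aR)-1-hydroxy-7-(2-hydroxypropan-2-yl)-1,4a-dimethyl-6-oxo-1,2,3,4,4a,5,6,8a-octahydronaphthalen-2-yl (2Z)-2-methylbut-2-enoate | C/C=C(/C)C(=O)O[C@@H]1CC[C@]2(C)CC(=O)C(C(C)(C)O)=C[C@H]2[C@]1(C)O | target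

## Step count and risks

Total steps: 10. Longest linear sequence: 10 (1 to 19); 4, 11 and 17 are purchased.

**Step 8 (Proposed new method).** What may go wrong: weak enantiofacial discrimination by the chelated aluminium binaphtholate, slow exchange of the product alkoxide, competing cis ring fusion, or drain of the cis-dienone through reversible oxa-6π ring closure with E/Z scrambling at C4=C5. Fallback with known chemistry, from 13 back to 16: uncatalysed thermal intramolecular Diels–Alder reaction of 13 (toluene, BHT, 80–110 °C) should give 14 as the racemate, that is together with its enantiomer, the (4aS,8aS)-dienone F1. Dihydroxylation as in step 9 then gives 16 together with its enantiomer, the (4aS,5R,6S,8aS)-triol F2. Esterification of the secondary hydroxyl with (S)-2-methoxy-2-phenylacetic acid (DCC, DMAP, CH2Cl2) gives two diastereomers, the (2S)-2-methoxy-2-phenylacetate of 16 F3 and the (2S)-2-methoxy-2-phenylacetate of the enantiomeric triol F4, to be separated on silica gel. Methanolysis of F3 (K2CO3, MeOH) returns 16 as a single enantiomer, and the route continues with step 10.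

**Step 7.** What may go wrong: migration of the C1=C10 double bond into conjugation with the new ketone under traces of acid or base, and uncontrolled cyclisation or geometric scrambling of the cis-dienone during oxidation and isolation. Fallback, from 8 back to 13, without any alcohol oxidation: the vinyllithium 9 generated as in step 5 is acylated with N-methoxy-N-methylcarbamoyl chloride (−78 °C) to give the Weinreb amide (2Z,4E)-2-(2-hydroxypropan-2-yl)-N-methoxy-N,5-dimethylhepta-2,4,6-trienamide F5. Addition of 11 (excess, THF, −78 to 0 °C) stops at the chelated tetrahedral adduct and releases 13 only on mild acidic quench.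

**Step 10.** What may go wrong: Z to E isomerisation of the angelate to the tiglate, and sluggish acylation of the hindered axial hydroxyl next to the quaternary carbinol. Fallback, from 16 to 19, building the (Z)-alkene after the ester bond: acylation of the secondary hydroxyl with 2-[bis(2,2,2-trifluoroethoxy)phosphoryl]propanoic acid (DCC, CH2Cl2) gives the phosphonate ester of 16 F6. Still–Gennari olefination with acetaldehyde (KHMDS, 18-crown-6, THF, −78 °C) should then give the (Z)-2-methylbut-2-enoate 19.

## Further compounds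

F1 | step 8 | (4aS,8aS)-3-(2-hydroxypropan-2-yl)-5,8a-dimethyl-4a,7,8,8a-tetrahydronaphthalen-2(1H)-one (enantiomer of 14) | CC1=CCC[C@@]2(C)CC(=O)C(C(C)(C)O)=C[C@H]12
F2 | step 8 | (4aS,5R,6S,8aS)-5,6-dihydroxy-3-(2-hydroxypropan-2-yl)-5,8a-dimethyl-4a,5,6,7,8,8a-hexahydronaphthalen-2(1H)-one (enantiomer of 16) | O[C@H]1CC[C@@]2(C)CC(=O)C(C(C)(C)O)=C[C@@H]2[C@@]1(C)O
F3 | step 8 | (2S)-2-methoxy-2-phenylacetate of 16 at the secondary hydroxyl | CO[C@H](C(=O)O[C@@H]1CC[C@]2(C)CC(=O)C(C(C)(C)O)=C[C@H]2[C@]1(C)O)c1ccccc1
F4 | step 8 | (2S)-2-methoxy-2-phenylacetate of F2 at the secondary hydroxyl | CO[C@H](C(=O)O[C@H]1CC[C@@]2(C)CC(=O)C(C(C)(C)O)=C[C@@H]2[C@@]1(C)O)c1ccccc1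
F5 | step 7 | (2Z,4E)-2-(2-hydroxypropan-2-yl)-N-methoxy-N,5-dimethylhepta-2,4,6-trienamide | CC(C)(O)/C(C(=O)N(C)OC)=C/C=C(C)/C=C
F6 | step 10 | 2-[bis(2,2,2-trifluoroethoxy)phosphoryl]propanoate of 16 at the secondary hydroxyl (both epimers at the phosphonate carbon) | CC(C(=O)O[C@@H]1CC[C@]2(C)CC(=O)C(C(C)(C)O)=C[C@H]2[C@]1(C)O)P(=O)(OCC(F)(F)F)OCC(F)(F)F
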